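Ring A (C6–C11; target numbered as a spiro[5.5]undecane, C1 = CMe2, C6 = spiro carbon) is read as a masked cyclohexane-1,4-dione: its two fully substituted carbons, C6 and C9 (CMeCl), face each other across two CH2CH2 arms. The key step stitches the C10–C11 arm between two acyclic esters, methyl 4-nitrobutanoate and tert-butyl acrylate, by a tandem nitro-Michael/Dieckmann reaction that forms C9–C10 and C11–C6 and leaves C6 (ketone) and C9 (nitro) differentiated. Ring B is then annulated on C6, the achiral spirotrione is desymmetrised by a chiral lithium amide, a C5 hydroxyl tethers the trans bromine/chlorine pair onto C8/C9, and a CBS reduction sets C4.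

Key step: step 1

Remark on numbering: the locants of the target (C1 CMe2, C2 CBr, C3 =CH, C4 CHOH, C5 C(=CH2), C6 spiro carbon, C7 CH2, C8 CHBr, C9 C(Me)Cl, C10 and C11 CH2; ring A = C6–C11, ring B = C1–C6) are used for the same carbons in all intermediates. The two CH2CH2 arms of ring A are enantiotopic in 11 and 12; the arm made in step 1 is counted as C10–C11.

Step 1
Reactants: 1 methyl 4-nitrobutanoate; 2 tert-butyl acrylate
Product: 4 tert-butyl 5-nitro-2-oxocyclohexane-1-carboxylate, via nitro diester 3 (not isolated)
Conditions: DBU (cat.), MeCN, 0 °C to rt; then KOtBu (2.2 equiv), THF, 0 °C to rt; AcOH quench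
Reagents that add atoms: none
Why: DBU generates the nitronate of 1, which adds to tert-butyl acrylate (nitro-Michael addition) and makes the C9–C10 bond; KOtBu then forms the tert-butyl ester enolate of 3, whose α-carbon (C11) acylates the methyl ester carbon (C6) in a Dieckmann condensation that makes the C11–C6 bond and closes ring A. The closest known reaction type is the tandem nitroalkane Michael addition/Dieckmann cyclisation used for 4-nitrocyclohexanones. Ring A closes in the 6-exo-trig (enolexo) mode. The two stereocentres of 4 (C11 and C9) form without control and need none, because C11 is cleared by the decarboxylation in step 2 and C9 by the Nef reaction in step 6. The step needs monoaddition of the nitronate and one direction of acylation: the first should follow from the lower reactivity of the secondary nitronate towards one equivalent of acrylate, the second from the tert-butyl ester, a poor acyl acceptor, so that only the methyl ester carbonyl is attacked.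

Step 2
Reactants: 4 tert-butyl 5-nitro-2-oxocyclohexane-1-carboxylate
Product: 5 4-nitrocyclohexan-1-one
Conditions: CF3CO2H, CH2Cl2, rt; then toluene, 80 °C
Reagents that add atoms: none
Why: Acidolysis of the tert-butyl ester and decarboxylation of the resulting β-keto acid should give the achiral ketone, in which C6 is a free carbonyl and C9 carries the nitro group as a masked carbonyl.

Step 3
Reactants: 5 4-nitrocyclohexan-1-one; 6 dimethyl malonate
Product: 7 dimethyl 2-(4-nitrocyclohexylidene)propanedioate
Conditions: TiCl4, pyridine, THF, 0 °C to rt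
Reagents that add atoms: none
Why: Knoevenagel condensation at C6 under TiCl4/pyridine should give the tetrasubstituted, doubly activated alkene, the weakly basic medium leaving the secondary nitro group alone; no stereocentre is formed.

Step 4
Reactants: 8 3-bromo-3-methylbutan-2-one
Product: 9 trimethyl[(3-methylbut-2-en-2-yl)oxy]silane
Conditions: Zn dust, Me3SiCl, Et2O, rt; distillation
Reagents that add atoms: chlorotrimethylsilane C[Si](C)(C)Cl
Why: Reductive silylation of the tertiary α-bromo ketone (zinc enolate formation, then O-silylation) should give the tetrasubstituted silyl enol ether regiospecifically, which direct enolisation of 3-methylbutan-2-one would not.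

Step 5
Reactants: 7 dimethyl 2-(4-nitrocyclohexylidene)propanedioate; 9 trimethyl[(3-methylbut-2-en-2-yl)oxy]silane
Product: 10 dimethyl 2-[1-(2-methyl-3-oxobutan-2-yl)-4-nitrocyclohexyl]propanedioate
Conditions: TiCl4, CH2Cl2, −78 °C to −40 °C; aq. NaHCO3
Reagents that add atoms: none
Why: A Mukaiyama–Michael addition of the CMe2 terminus of 9 to the doubly activated β-carbon C6 should join the two fully substituted carbons C1 and C6 under non-basic conditions that tolerate the nitro group; the cis/trans isomers about C6/C9 need no control because C9 becomes a carbonyl carbon in step 6.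

Step 6
Reactants: 10 dimethyl 2-[1-(2-methyl-3-oxobutan-2-yl)-4-nitrocyclohexyl]propanedioate
Product: 11 1,1-dimethylspiro[5.5]undecane-2,4,9-trione
Conditions: NaOMe, MeOH, reflux; aq. NaOH, reflux; then added to cold aq. H2SO4, then 60 °C
Reagents that add atoms: water O
Why: Methoxide should bring about the Claisen condensation of the methyl ketone enolate (C3) onto a malonate ester (C4), as in the classical dimedone synthesis; hydroxide then saponifies the remaining ester, and acidification of the nitronate salt effects the Nef reaction at C9 and the decarboxylation at C5, so that the achiral trione results.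

Step 7
Reactants: 11 1,1-dimethylspiro[5.5]undecane-2,4,9-trione
Product: 12 4-methoxy-1,1-dimethylspiro[5.5]undec-3-ene-2,9-dione
Conditions: Me2SO4, K2CO3, acetone, reflux
Reagents that add atoms: dimethyl sulfate COS(=O)(=O)OC
Why: O-Methylation of the dione enolate (vinylogous ester formation) should take place at the less hindered oxygen on C4, remote from the gem-dimethyl group; this masks the acidic dione for step 8 and places the leaving group for step 10, and no stereocentre is formed.

Step 8
Reactants: 12 4-methoxy-1,1-dimethylspiro[5.5]undec-3-ene-2,9-dione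
Product: 13 (6S)-4-methoxy-1,1-dimethyl-2-oxospiro[5.5]undeca-3,8-dien-9-yl trifluoromethanesulfonate
Conditions: lithium (R,R)-bis(1-phenylethyl)amide, LiCl, THF, −78 °C; then PhNTf2, −78 °C to 0 °C
Reagents that add atoms: N-phenylbis(trifluoromethanesulfonimide) O=S(=O)(N(c1ccccc1)S(=O)(=O)C(F)(F)F)C(F)(F)F
Why: Enantioselective deprotonation by a chiral lithium amide (known for 4,4-disubstituted cyclohexanones) removes one of the two enantiotopic axial α-protons of the C9 ketone of achiral 12 and triflation traps the enolate, so that the position of the C8=C9 double bond fixes the spiro carbon C6 as (S); the sense is assigned by analogy with 4-tert-butylcyclohexanone, C1 taking the part of the equatorial tert-butyl group, and the antipodal amide would be used if the sense proved opposite.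

Step 9
Reactants: 13 (6S)-4-methoxy-1,1-dimethyl-2-oxospiro[5.5]undeca-3,8-dien-9-yl trifluoromethanesulfonate
Product: 14 (6S)-4-methoxy-1,1,9-trimethylspiro[5.5]undeca-3,8-dien-2-one
Conditions: MeZnCl, Pd(PPh3)4 (cat.), THF, 50 °C
Reagents that add atoms: methylzinc chloride C[Zn]Cl
Why: Negishi cross-coupling of the enol triflate should install the C9 methyl group without moving the double bond, the vinylogous ester being inert to the organozinc reagent.

Step 10
Reactants: 14 (6S)-4-methoxy-1,1,9-trimethylspiro[5.5]undeca-3,8-dien-2-one
Product: 15 (6S)-2-bromo-1,1,9-trimethylspiro[5.5]undeca-2,8-dien-4-one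
Conditions: (COBr)2, CH2Cl2, 0 °C to rt
Reagents that add atoms: oxalyl bromide O=C(Br)C(=O)Br
Why: Vilsmeier-type activation: oxalyl bromide acylates the carbonyl oxygen on C2, bromide adds to C2 with loss of the oxalate (CO, CO2), and demethylation of the resulting oxocarbenium ion by bromide frees the C4 ketone, so that oxygen and halogen are transposed and the bromine should end on the hindered carbon next to the gem-dimethyl group.

Step 11
Reactants: 15 (6S)-2-bromo-1,1,9-trimethylspiro[5.5]undeca-2,8-dien-4-one
Product: 16 (6S)-2-bromo-1,1,5,9-tetramethylspiro[5.5]undeca-2,8-dien-4-one (C5 epimers)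
Conditions: LiN(iPr)2, THF, −78 °C; MeI, DMPU, −78 °C to −20 °C
Reagents that add atoms: iodomethane CI
Why: Kinetic α'-deprotonation at C5, the only enolisable position of the enone, and enolate C-methylation bring in the carbon that becomes the exocyclic methylene; the new C5 stereocentre is of no consequence because C5 becomes trigonal in step 15.

Step 12
Reactants: 16 (6S)-2-bromo-1,1,5,9-tetramethylspiro[5.5]undeca-2,8-dien-4-one
Product: 17 (6R)-2-bromo-5-hydroxy-1,1,5,9-tetramethylspiro[5.5]undeca-2,8-dien-4-one (C5 epimers)
Conditions: KN(SiMe3)2, THF, −78 °C; 3-phenyl-2-(phenylsulfonyl)oxaziridine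
Reagents that add atoms: 3-phenyl-2-(phenylsulfonyl)oxaziridine O=S(=O)(c1ccccc1)N1OC1c1ccccc1
Why: Enolate hydroxylation with an N-sulfonyloxaziridine at the tertiary C5 should give the tertiary α-ketol whose hydroxyl is the tether for step 13; both C5 epimers are carried on (the C6 descriptor changes only through the priority rules).

Step 13
Reactants: 17 (6R)-2-bromo-5-hydroxy-1,1,5,9-tetramethylspiro[5.5]undeca-2,8-dien-4-one
Product: 18 (6R,8S,9S)-2,8-dibromo-5,9-epoxy-1,1,5,9-tetramethylspiro[5.5]undec-2-en-4-one (C5 epimers)
Conditions: NBS, CH2Cl2, 0 °C, dark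
Reagents that add atoms: N-bromosuccinimide O=C1CCC(=O)N1Br
Why: Bromoetherification, as in the closure of α-terpineol-type cyclohexenyl carbinols to 2-oxabicyclo[2.2.2]octanes: the C5 hydroxyl can reach only the face of ring A on which C5 stands and attacks the tertiary C9, so the bromonium ion must lie on the opposite face and bromine arrives at C8 anti to the new C9–O bond and cis to C1, which sets C8 (S) and C9 (S) relative to C6; the electron-poor bromoenone double bond should not react.

Step 14
Reactants: 18 (6R,8S,9S)-2,8-dibromo-5,9-epoxy-1,1,5,9-tetramethylspiro[5.5]undec-2-en-4-one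
Product: 19 (6R,8S,9S)-2,8-dibromo-9-chloro-5-hydroxy-1,1,5,9-tetramethylspiro[5.5]undec-2-en-4-one (C5 epimers)
Conditions: TiCl4, CH2Cl2, −78 °C to −40 °C; aq. NaHCO3
Reagents that add atoms: titanium tetrachloride Cl[Ti](Cl)(Cl)Cl
Why: Lewis acid cleavage of a tertiary alkyl ether: TiCl4, held by the C4 carbonyl and the ether oxygen, should ionise the C9–O bond with participation of the antiperiplanar C8 bromine, and chloride opens the bromonium ion at the tertiary C9 from the face the oxygen left, so that chlorine replaces oxygen with retention and the trans bromochloride results; the C5–O bond, α to the ketone, should not ionise.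

Step 15
Reactants: 19 (6R,8S,9S)-2,8-dibromo-9-chloro-5-hydroxy-1,1,5,9-tetramethylspiro[5.5]undec-2-en-4-one
Product: 20 (6S,8S,9S)-2,8-dibromo-9-chloro-1,1,9-trimethyl-5-methylidenespiro[5.5]undec-2-en-4-one
Conditions: methyl N-(triethylammoniosulfonyl)carbamate, toluene, 50 °C
Reagents that add atoms: none
Why: Burgess dehydration (syn-elimination of the sulfamate ester) of the tertiary ketol can use only the methyl hydrogens, since C6 is quaternary and C4 is a carbonyl carbon, so the exocyclic methylene should form regiospecifically under neutral conditions that spare the secondary bromide and the tertiary chloride; both C5 epimers converge.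

Step 16
Reactants: 20 (6S,8S,9S)-2,8-dibromo-9-chloro-1,1,9-trimethyl-5-methylidenespiro[5.5]undec-2-en-4-one
Product: 21 (4R,6S,8S,9S)-2,8-dibromo-9-chloro-1,1,9-trimethyl-5-methylidenespiro[5.5]undec-2-en-4-ol
Conditions: (S)-2-methyl-CBS-oxazaborolidine (cat.), catecholborane, toluene, −78 °C
Reagents that add atoms: none
Why: Corey–Bakshi–Shibata reduction should reduce the cross-conjugated ketone in the 1,2-sense under reagent control, the α-branched methylidene flank acting as the large group and the CH=CBr flank as the small one, which with the (S)-catalyst should give the (4R) alcohol; the ring A stereocentres are too remote to interfere.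

Compound list
1 | methyl 4-nitrobutanoate | COC(=O)CCC[N+](=O)[O-] | starting material
2 | tert-butyl acrylate | C=CC(=O)OC(C)(C)C | starting material
3 | 1-tert-butyl 7-methyl 4-nitroheptanedioate (racemic, not isolated) | COC(=O)CCC(CCC(=O)OC(C)(C)C)[N+](=O)[O-] | intermediate
4 | tert-butyl 5-nitro-2-oxocyclohexane-1-carboxylate (mixture of stereoisomers) | CC(C)(C)OC(=O)C1CC(CCC1=O)[N+](=O)[O-] | intermediate
5 | 4-nitrocyclohexan-1-one | O=C1CCC(CC1)[N+](=O)[O-] | intermediate
6 | dimethyl malonate | COC(=O)CC(=O)OC | starting material
7 | dimethyl 2-(4-nitrocyclohexylidene)propanedioate | COC(=O)C(C(=O)OC)=C1CCC(CC1)[N+](=O)[O-] | intermediate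
8 | 3-bromo-3-methylbutan-2-one | CC(=O)C(C)(C)Br | starting material
9 | trimethyl[(3-methylbut-2-en-2-yl)oxy]silane | CC(C)=C(C)O[Si](C)(C)C | intermediate
10 | dimethyl 2-[1-(2-methyl-3-oxobutan-2-yl)-4-nitrocyclohexyl]propanedioate (cis/trans mixture) | COC(=O)C(C(=O)OC)C1(CCC(CC1)[N+](=O)[O-])C(C)(C)C(C)=O | intermediate
11 | 1,1-dimethylspiro[5.5]undecane-2,4,9-trione (achiral) | CC1(C)C(=O)CC(=O)CC12CCC(=O)CC2 | intermediate
12 | 4-methoxy-1,1-dimethylspiro[5.5]undec-3-ene-2,9-dione (achiral) | C1C(OC)=CC(=O)C(C)(C)C12CCC(=O)CC2 | intermediate
13 | (6S)-4-methoxy-1,1-dimethyl-2-oxospiro[5.5]undeca-3,8-dien-9-yl trifluoromethanesulfonate | C1C(OC)=CC(=O)C(C)(C)[C@]12CCC(OS(=O)(=O)C(F)(F)F)=CC2 | intermediate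
14 | (6S)-4-methoxy-1,1,9-trimethylspiro[5.5]undeca-3,8-dien-2-one | C1C(OC)=CC(=O)C(C)(C)[C@]12CCC(C)=CC2 | intermediate
15 | (6S)-2-bromo-1,1,9-trimethylspiro[5.5]undeca-2,8-dien-4-one | C1C(=O)C=C(Br)C(C)(C)[C@]12CCC(C)=CC2 | intermediate
16 | (6S)-2-bromo-1,1,5,9-tetramethylspiro[5.5]undeca-2,8-dien-4-one (C5 epimers) | CC1C(=O)C=C(Br)C(C)(C)[C@]12CCC(C)=CC2 | intermediate
17 | (6R)-2-bromo-5-hydroxy-1,1,5,9-tetramethylspiro[5.5]undeca-2,8-dien-4-one (C5 epimers) | CC1(O)C(=O)C=C(Br)C(C)(C)[C@]12CCC(C)=CC2 | intermediate
18 | (6R,8S,9S)-2,8-dibromo-5,9-epoxy-1,1,5,9-tetramethylspiro[5.5]undec-2-en-4-one (oxygen bridge C5–O–C9; C5 epimers) | CC13C(=O)C=C(Br)C(C)(C)[C@]12CC[C@](C)(O3)[C@@H](Br)C2 | intermediate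
19 | (6R,8S,9S)-2,8-dibromo-9-chloro-5-hydroxy-1,1,5,9-tetramethylspiro[5.5]undec-2-en-4-one (C5 epimers) | CC1(O)C(=O)C=C(Br)C(C)(C)[C@]12CC[C@](C)(Cl)[C@@H](Br)C2 | intermediate
20 | (6S,8S,9S)-2,8-dibromo-9-chloro-1,1,9-trimethyl-5-methylidenespiro[5.5]undec-2-en-4-one | C=C1C(=O)C=C(Br)C(C)(C)[C@]12CC[C@](C)(Cl)[C@@H](Br)C2 | intermediate
21 | (4R,6S,8S,9S)-2,8-dibromo-9-chloro-1,1,9-trimethyl-5-methylidenespiro[5.5]undec-2-en-4-ol | C=C1[C@H](O)C=C(Br)C(C)(C)[C@]12CC[C@](C)(Cl)[C@@H](Br)C2 | target

Total step count: 16. Longest linear sequence: 15 steps (steps 1–3 and 5–16; step 4 prepares reagent 9).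

Steps most likely to fail

Step 5. The bond between the two fully substituted carbons C1 and C6 may not form: the silyl enol ether may be lost by protodesilylation, or the adduct may revert by retro-Michael cleavage. Fallback, from 7 back to 10: a Hosomi–Sakurai reaction of 7 with prenyltrimethylsilane (TiCl4, CH2Cl2, −78 °C), in which the allylsilane attacks through its disubstituted γ-carbon, should give dimethyl 2-[1-(2-methylbut-3-en-2-yl)-4-nitrocyclohexyl]propanedioate F1. Wacker oxidation of its vinyl group (PdCl2, CuCl, O2, DMF–H2O) then gives 10, so that the carbonyl group is introduced only after the congested bond is made.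

Step 10. Bromide transfer to the hindered C2 may be slow, so that the activated vinylogous ester returns dione-derived material or loses its alkoxy group without transposition (wrong regiochemistry of the bromoenone). Fallback, from 14 back to 15: mild acid hydrolysis (aq. HCl, THF) should give (6S)-1,1,9-trimethylspiro[5.5]undec-8-ene-2,4-dione F2, which with Ph3P·Br2 and Et3N gives both β-bromoenones. Compound 15 is separated from its regioisomer (6S)-4-bromo-1,1,9-trimethylspiro[5.5]undeca-3,8-dien-2-one F3, and F3 is hydrolysed back to F2 (aq. NaOH) and resubmitted.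

Step 14. Ionisation of the bridged ether may proceed without bromine participation, or the product may ionise again: loss of configuration at C9, elimination to a diene, or exchange of bromine and chlorine between C8 and C9. Fallback, from 17 directly to 19 (18 is bypassed and no compound outside the list is made, F0): an alcohol-directed bromochlorination, in which the titanium alkoxide formed from 17 and ClTi(OiPr)3 delivers chloride to C9 on the face of C5 while NBS supplies bromine to the opposite face.

Further compounds
F1 | step 5 | dimethyl 2-[1-(2-methylbut-3-en-2-yl)-4-nitrocyclohexyl]propanedioate | COC(=O)C(C(=O)OC)C1(CCC(CC1)[N+](=O)[O-])C(C)(C)C=C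
F2 | step 10 | (6S)-1,1,9-trimethylspiro[5.5]undec-8-ene-2,4-dione | C1C(=O)CC(=O)C(C)(C)[C@]12CCC(C)=CC2
F3 | step 10 | (6S)-4-bromo-1,1,9-trimethylspiro[5.5]undeca-3,8-dien-2-one | C1C(Br)=CC(=O)C(C)(C)[C@]12CCC(C)=CC2
F0 | step 14 | none | none
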